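0.150 is the dose at which west reads 12.1 % and north-west reads 11.3 %, a gap of 0.8 percentage points against a scatter of 0.5 points per reading. By dose I mean J charge times time, counted in units of cedar's product at 20 min. West gets there at 2.00 min and north-west at 1.50 min, the same product. So I read Q's fraction of the D charged as a function of dose.

| flask | D | J | remark | time | volume of the second phase over the first |
|---|---|---|---|---|---|
| west | 0.080 M | 6 equiv | run made earlier |  |  |
| north-west | 0.080 M | 8 equiv | run made earlier |  |  |
| cedar | 0.080 M | 4.00 equiv |  | 20 min | 2.0 |
| alder | 0.12 M | 4.00 equiv |  | 20 min | 2.0 |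
| elm | 0.15 M | 4.00 equiv |  | 20 min | 2.0 |
| birch | 0.25 M | 4.00 equiv |  | 20 min | 2.0 |
| maple | 0.40 M | 4.00 equiv |  | 20 min | 2.0 |

| run | time / min | Q / % |
|---|---|---|
| west | 1.00 | 4.1 |
| west | 2.00 | 12.1 |
| west | 5.00 | 31.3 |
| west | 12.0 | 32.3 |
| north-west | 1.50 | 11.3 |
| north-west | 4.00 | 30.9 |
| north-west | 8.00 | 35.2 |
| north-west | 12.0 | 26.9 |

(standard deviation of a reading: 0.5 percentage points)

- in the second phase: J; everything else is in the first
- charges count per volume of the first phase; a concentration in a rate is the amount of a species over the volume of its own phase; every rate counts per litre of the first phase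
- on the list of suspects stand: Z + Q -> E; Z <-> J; D + Z -> Q; Z + Q -> X; Q <-> L
- the earlier runs hold the two phases in the same ratio of volumes as the flask asked about
- "hardly changes" means that all values lie within two and a half points (for a concentration: within two and a half percent of the largest)

1. [Q] at the end for cedar, alder, elm, birch, maple, in this order
2. the course of these numbers from the first flask to the last (hardly changes / falls, then rises / rises all the way / falls all the way / rises, then falls)

Equivalents and time stay fixed in the row, so each flask's dose is its D over cedar's D, and maple reaches 5.00. Both earlier runs hold D fixed, so this stretch is my assumption.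

I build the flask up. Take the main step first, D + Z → Q. Q's fraction then climbs with dose, and the row rises with D. Now add the feed of Z from J. West's Q grows 2.95 times from 1.00 min to 2.00 min, more than the time grows, and I read that as a lag at the start. The tail readings lie past it.

Now add the losses of Q. The readings can't separate E, X and L, so I take them as one tail. West at dose 0.900 reads 32.3 %, and north-west at dose 1.20 reads 26.9 %. I take the logarithm of the fraction as a straight line in dose, a pseudo-first-order decay with dose in place of time. Read off these two scattered readings, its slope gives the tenfold dose, the dose that cuts Q's fraction by one power of ten: 3.78.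

Since [Q] is the D charged times the fraction, the logarithm of the D charged gains along the row while the tail loses. The two slopes match at dose 1.64, which is D near 0.131 M. My line gives these fractions along the row: 30.4 %, 22.4 %, 17.8 %, 8.32 % and 2.65 %.

The forecast gives 0.0254 M, 0.0281 M, 0.0267 M, 0.0167 M and 0.0056 M, and its course rises, then falls. For maple that is a fraction of 1.40 %, below mine. It warns: “Extrapolating to high D is the main uncertainty.”

The flasks give 0.0215 M, 0.0259 M, 0.0267 M, 0.0219 M and 0.0115 M; the course rises, then falls.

    Z + Q → E (k = 0.0111 M⁻¹ s⁻¹)
    Z ⇌ J, rate k2*([Z] - [J]/K2) per volume of the first phase (partition coefficient = 1.77, kL = 0.00972 s⁻¹)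
    D + Z → Q (k = 0.0262 M⁻¹ s⁻¹)
    Z + Q → X (k = 0.00949 M⁻¹ s⁻¹)
    Q ⇌ L (K = 17.0, k = 6.40 × 10⁻⁴ s⁻¹)

In cedar at 3.00 min, Q is made 4.58 times faster than it is used, each step taken net. In cedar at 20.0 min, Z still goes 1.8 times faster into Q than into E. Cedar's dose is 0.265 of a tenfold dose, and its Q stands at 26.8 %. Maple's dose is 1.32 tenfold doses, and its Q stands at 2.88 %.

All runs were computed for substances that don't exist, noise included.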